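Follow the amber flask in time: target climbs to 60.6% by 60.0 h, and later readings add little.

| setting | amber | blue | flask |
|---|---|---|---|
| substrate | 0.020 M | 0.013 M | 0.020 M |
| partner | 0.024 M | 0.024 M | 0.0240 M |
| capture agent | 1 mM | 1 mM | 1.00 mM |
| remark | the very flask that is asked about, followed so far | run made earlier |  |
| time |  |  | 8.0 d |

- amber (time / h: target / %): 10.0: 29.0; 30.0: 54.4; 60.0: 60.6; 96.0: 61.1; 120: 61.9; 144: 62.9
- blue (time / h: target / %): 1.33: 0.2; 2.00: 0.2; 4.00: 9.1; 6.00: 18.0; 10.0: 32.4; 15.0: 43.7

(standard deviation of a reading: 1 percentage point)

- spring: at 8.0 d add substrate, 50.0% of the amount charged, then wait 4.0 d
- noon: at 8.0 d take out 90% of the target then present, then wait 4.0 d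
- summer: change nothing and wait 4.0 d more
- dusk: at 8.0 d add partner, 50.0% of the amount charged, then wait 4.0 d

- target that was removed still counts
- the earlier runs were read with a standard deviation of 1 percentage point
- steps under discussion: open intermediate + capture agent -> trapped intermediate; partner -> second intermediate; 2 second intermediate -> homo product; substrate <-> open intermediate; open intermediate + second intermediate -> target
- additions bring no volume worth counting

- target, in percent of the substrate first charged, at 8.0 d
- the option that brings most further target ("none" if no option brings more than 2 percentage points) (spring / noon / summer / dusk / none)
- target present, with what was taken out counted in, in percent of the substrate first charged, after spring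
- target present, with what was taken out counted in, in percent of the substrate first charged, after summer

1. Read the late end. The last 3 amber readings rise by 1.8 percentage points, against a scatter of 1 point on each, so treat them as flat. Take their mean, 62.0%, as my answer for the target at 8.0 d.

2. Face the puzzle. Each target takes one substrate and one partner, and amber holds more partner than substrate. Yet target stalls. Count the capture agent's charge as 5.00% of the substrate, trapped; that leaves 33.0% of the substrate charged unused, as substrate and open intermediate together.

3. Clear it up. Partner has a second exit: two second intermediates join to homo product. Amber's late readings give 0.516 target per partner charged: call this the partner share. If no partner remains, the rest stands as 0.00580 M of homo product. So treat partner as the limiting reagent here.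

4. Judge the options. Summer adds no partner, and neither does spring or noon, so expect amber to stay at 62.0% after each. Dusk adds 0.0120 M of partner. At the same partner share, that makes 31 points more target, less than the unused 33.0%. Choose dusk.

5. Hold this against the forecast: 63.5% now, 65% after spring, 64.3% after summer, and dusk as best, since “Fresh partner converts remaining substrate”.

The flask gives 62.0% now, 62.0% after spring, 62.0% after summer, and dusk as best, with 22 points against my 31 points.

    open intermediate + capture agent → trapped intermediate (k = 91.4 L mol⁻¹ h⁻¹)
    partner → second intermediate (k = 0.162 h⁻¹)
    2 second intermediate → homo product (k = 7.65 L mol⁻¹ h⁻¹)
    substrate ⇌ open intermediate (K = 0.961, k = 0.321 h⁻¹)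
    open intermediate + second intermediate → target (k = 14.3 L mol⁻¹ h⁻¹)

Now carry the partner share to the neighbouring flask charged with 0.014 M of partner. There, 0.516 predicts 36.1% target. The neighbour ends with partner at 0%, homo product at 0.00240 M and target at 46.0%, so its partner share is 0.657, higher than amber's 0.516.

(The runs are simulated with made-up constants, and the scatter is random.)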